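Molar per hour is the unit in which the earlier runs agree: up to 2.50 h the cedar run loses 0.138 M h⁻¹ of solid electrophile and the oak run 0.141 M h⁻¹, the same despite different charges.

common to all: nucleophile 0.558 M
- cedar: solid electrophile 0.43 M; scavenger 0.093 M; run made earlier
- oak: solid electrophile 0.68 M; scavenger 0.093 M; run made earlier
- flask: solid electrophile 0.31 M; scavenger 0.0930 M; time 3.0 h

- cedar (time / h: solid electrophile / %, product / %): 0.333: 84, 6; 0.833: 64, 18; 1.50: 46, 33; 2.50: 20, 52
- oak (time / h: solid electrophile / %, product / %): 0.200: 91, 3; 0.417: 91, 8; 1.00: 73, 15; 2.50: 48, 33

(scatter of a reading: 1.5 percentage points)

1. part of the solid electrophile that has reacted (what has only dissolved counts as not reacted) at 3.0 h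
2. share of free nucleophile in free nucleophile and protonated nucleophile together, at 3.0 h

- what is said of acid set free includes idle adduct
- solid electrophile is a solid; its amount is given per volume of the solution
- the numbers in the tables scatter by 1.5 percentage points (one standard deviation)
- steps under discussion: nucleophile + acid set free <-> protonated nucleophile; acid set free + scavenger -> scavenged by-product; nucleophile + acid set free <-> idle adduct; electrophile + nucleophile -> acid set free + product; solid electrophile <-> electrophile; electrophile <-> dormant form
- at the start none of the solid electrophile is in solution
- what has only dissolved of solid electrophile counts as not reacted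
- what has gone from electrophile into another species counts as reacted, even if it can come back
- the earlier runs do not show how much of nucleophile is bound; that part of a forecast is a guess

How long does the solid last in the flask? At that loss I reckon that its 0.31 M lasts 2.25 h, less than the 3.0 h asked.

How much product stands at 3.0 h? The cedar run makes 0.0894 M h⁻¹ of product and holds a pool of 0.120 M that has left the solid without becoming product, so I let the pool drain at 0.743 h⁻¹. By this estimate the pool in the flask falls to 0.0623 M, leaving 0.248 M of product. Dissolved electrophile in the pool counts as unreacted and dormant form as reacted, so my guess for c is midway between 80.0% and 100 percent: 90.0%.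

Where does the acid go? Each product sets one acid free. I guess that the scavenger has taken its full 0.0930 M by then and that the acid surplus, product minus scavenger charged 0.155 M, sits on nucleophile. Of the 0.310 M of nucleophile not in product, the free share is then 50.1%.

The forecast gives 92% and 62%, both higher than my figures, and says of the binding “this part is a guess”.

The flask gives 90.0% and 57.0%.

    nucleophile + acid set free ⇌ protonated nucleophile, settled at all times (K = 120 M⁻¹)
    acid set free + scavenger → scavenged by-product (k = 7.60 M⁻¹ min⁻¹)
    nucleophile + acid set free ⇌ idle adduct, settled at all times (K = 1.40 M⁻¹)
    electrophile + nucleophile → acid set free + product (k = 0.0870 M⁻¹ min⁻¹)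
    solid electrophile ⇌ electrophile, rate k5*(cs5 - [electrophile]) while solid is left; crystals form when [electrophile] > cs5 (solubility = 0.100 M, k = 0.0460 min⁻¹)
    electrophile ⇌ dormant form (K = 1.00, k = 0.0220 min⁻¹)

In the flask, the half-life of scavenger by its reaction with acid set free is 0.24 h at 3.00 h, shorter than the 3.0 h run. Scavenger left there is 2.6%. With the flask's product of 76.2% of the charge, the surplus is 0.143 M, beside 0.138 M of protonated nucleophile, and it gives a free share of 55.5%. A neighbour flask, like this one but with 0.056 M of scavenger, has 74.5% product, so its surplus is 0.175 M and its reckoned share 46.4%, while it stands at 49.2%.

The numbers in the tables are calculated with constants of no real substance.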